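Thursday's run slows. Left-handed product reads 34% at 0.200 min but 48% at 2.50 min, and left-handed substrate still reads 3%. Friday's run, with less catalyst and more partner, reads 0% of left-handed substrate at 1.33 min. Partner looks like the limiting reagent in Thursday's run at 45 mM, although that charge exceeds the 30 mM of left-handed substrate. What to watch is the share of partner that reaches product.

| setting | Thursday's | Tuesday's | Friday's | flask |
|---|---|---|---|---|
| left-handed substrate | 30 mM | 30 mM | 30 mM | 30 mM |
| right-handed substrate | 30 mM | 30 mM | 30 mM | 30 mM |
| partner | 45 mM | 45 mM | 68 mM | 45.0 mM |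
| protic impurity | 1.5 mM | 1.5 mM | 1.5 mM | 1.50 mM |
| free catalyst | 2.1 mM | 3.3 mM | 1.5 mM | 1.5 mM |
| remark | run made earlier | run made earlier | run made earlier |  |
| time |  |  |  | 2.0 min |

| run | time / min | left-handed product / % | right-handed product / % | left-handed substrate / % |
|---|---|---|---|---|
| Thursday's | 0.200 | 34 | 0 | 14 |
| Thursday's | 0.333 | 41 | 0 | 9 |
| Thursday's | 0.667 | 42 | 2 | 5 |
| Thursday's | 1.33 | 45 | 0 | 6 |
| Thursday's | 2.50 | 48 | 0 | 3 |
| Tuesday's | 0.500 | 44 | 0 | 0 |
| Tuesday's | 1.00 | 49 | 2 | 0 |
| Tuesday's | 1.33 | 49 | 4 | 0 |
| Tuesday's | 2.00 | 51 | 2 | 1 |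
| Tuesday's | 2.50 | 49 | 0 | 0 |
| Friday's | 0.500 | 44 | 1 | 5 |
| Friday's | 1.00 | 47 | 0 | 6 |
| Friday's | 1.33 | 48 | 0 | 0 |
| Friday's | 2.00 | 49 | 2 | 0 |
| Friday's | 2.50 | 48 | 2 | 0 |

(readings scatter by 1.5 percentage points)

* excess of left-handed product over right-handed product in the product at 2.5 s
* excess of left-handed product over right-handed product in the product at 2.0 min
* part of the left-handed substrate and right-handed substrate charged together that has reacted at 2.0 min

- free catalyst is single-handed; left-handed substrate and right-handed substrate are mirror images of each other, charged as a racemate, each of them at the stated concentration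
- what was read earlier has a scatter of 1.5 percentage points, one standard deviation
- an excess is the difference of the two amounts in percent of their sum
- an excess is below zero if the other one leads

Thursday's left-handed product, taken as the partner's whole yield:

28.8 mM from 45 mM of partner, a share of 64.0%

The new flask charges the same partner, so this share gives 48.0% of left-handed product. The weak link is holding the share fixed, since the flask has less catalyst. Suppose instead that the productive path scales with catalyst and the waste does not. The share is then catalyst over catalyst plus the break-even catalyst, the charge at which partner divides equally between product and waste: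

break-even catalyst = 2.1 mM × (1/share − 1) = 1.18 mM

flask share = 55.9%, so 25.2 mM of left-handed product, or 42.0%

Right-handed product stays near the scatter in Thursday's run, reading 2% at most, so this reckoning commits to about 42.0% reacted.

The forecast gives more: 47% reacted (43% to 50%), with excesses of 98.5% (94% to 100%) early and 97% (91% to 99.5%) at 2.0 min. Its ground for the slowing is that “the impurity must poison it gradually”.

The flask gives excesses of 98.1% at 2.5 s and 98.6% at 2.0 min, with 44.3% reacted, left-handed product at 42.0% and unbound partner at 0.29% of its charge.

    free catalyst + left-handed substrate ⇌ catalyst intermediate A (K = 1000 M⁻¹, k = 410 M⁻¹ s⁻¹)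
    free catalyst + right-handed substrate ⇌ catalyst intermediate B (K = 30.0 M⁻¹, k = 240 M⁻¹ s⁻¹)
    partner + catalyst intermediate A → free catalyst + left-handed product (k = 99.0 M⁻¹ s⁻¹)
    partner + catalyst intermediate B → free catalyst + right-handed product (k = 2.90 M⁻¹ s⁻¹)
    2 partner → homo dimer (k = 2.10 M⁻¹ s⁻¹)
    partner + protic impurity → quenched reagent (k = 52.0 M⁻¹ s⁻¹)
    partner ⇌ dormant form (K = 1.00, k = 0.0270 s⁻¹)

The reckoning carries the same share to the neighbouring flask with 76 mM of partner and the catalyst unchanged: 55.9% of that charge is 42.5 mM, more than the 30 mM of left-handed substrate. The reckoning therefore expects that flask to use up its left-handed substrate. At 2.0 min the neighbour holds 0.0685% of left-handed substrate and 49.9% of left-handed product, with an excess of 96.8% and 51.9% reacted.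

The readings were computed for an exercise; scatter was added.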